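**Retrosynthetic overview**
- The tetralin is made last. It comes from its oxolane isomer by an acid-triggered ring expansion (C7–O bond out, C7–aryl bond in). A sulfonate keeps ring A out of this step and is removed at the end.
- Both oxolanes come from one unsymmetrical bis(α-hydroxy-α-benzyl-γ-lactone) by reduction and cyclodehydration. The two tertiary alcohols come from reductive hydroxylation of two benzylidene lactones.
- The benzylidene groups come from aldol condensation of a C2-symmetric bis-γ-lactone with the ring A and ring D aldehydes. The bis-lactone comes from a biaryl dialdehyde and two succinic anhydrides by an enantioselective aldol / β-lactone / four-to-five ring-expansion cascade.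
- All four arenes come from catechol. Order of ring formation: biaryl B–C, two γ-lactones, two oxolanes, tetralin.

Assumption: the biaryl axis has one ortho oxygen per ring and rotates freely, so no axial descriptor is needed; the sense of induction of the (2S,3R) catalyst in step 5 is assumed, and its enantiomer is used if it proves opposite.

Locants:
- Ring A is the 3-hydroxy-4-methoxybenzyl ring.
- Ring B is the biaryl ring on the oxolane, and ring C is the biaryl ring on the tetralin.
- Ring D is the fused tetralin arene.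
- In each half, C7 sits on ring B or C. C8 is its neighbour and bears C9. C8' is the carbinol carbon and bears C9' and the benzyl carbon C7'.

**Step 1**
Reactants: 1 catechol
Product: 2 guaiacol (2-methoxyphenol)
Conditions: MeI (0.9 equiv), K2CO3 (1.0 equiv), acetone, reflux
Reagents that add atoms: iodomethane CI
Why: Williamson O-methylation with catechol in slight excess and one equivalent of base stops at the monoether, and the leftover diol is washed out with water.

**Step 2**
Reactants: 2 guaiacol, 3 glyoxylic acid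
Product: 6 vanillin, via arylglycolic acid 4 (not isolated), via arylglyoxylic acid 5 (not isolated)
Conditions: 3 (50% aq), NaOH, H2O, 30 °C; then CuSO4 (cat.), air, 95 °C; then H2SO4 to pH 3
Reagents that add atoms: none
Why: The phenolate is hydroxyalkylated para to O by glyoxylate (electrophilic aromatic substitution), the glycolate is oxidised aerobically under copper catalysis, and the keto acid decarboxylates on acidification, which is the industrial vanillin sequence.

**Step 3**
Reactants: 6 vanillin (two molecules)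
Product: 7 dehydrodivanillin
Conditions: FeSO4·7H2O (cat.), Na2S2O8, H2O, 80 → 50 °C
Reagents that add atoms: none
Why: In this oxidative phenol coupling the phenoxyl radical has its para position and one ortho position blocked, so only C5–C5' coupling can occur, and the dimer precipitates.

**Step 4**
Reactants: 7 dehydrodivanillin
Product: 8 bis-MOM dialdehyde
Conditions: MOMCl, iPr2NEt, DMF, 0 °C → rt
Reagents that add atoms: chloromethyl methyl ether COCCl
Why: O-alkylation (MOM acetal protection) with a small electrophile reaches the flanked phenols and restores the electrophilicity of the aldehydes, which the phenolates would quench.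

**Step 5**
Reactants: 8 bis-MOM dialdehyde, 9 succinic anhydride (two molecules)
Product: 11 trans bis(paraconic acid), via bis-beta-lactone diacid 10 (not isolated)
Conditions: 9 (3 equiv), (2S,3R)-HyperBTM (isothiourea, 20 mol %), LiCl (1 equiv), iPr2NEt (3 equiv), CH2Cl2/THF, −40 → 0 °C; cold 0.5 M HCl wash
Reagents that add atoms: none
Why: Proposed new method: 9 N-acylates the isothiourea to an acyl isothiouronium carboxylate, iPr2NEt turns it into a (Z)-ammonium enolate held flat by the 1,5 O···S contact, the LiCl-activated aldehyde is attacked on the face away from the catalyst phenyl group (this forms C7–C8 and sets C8 as S in both halves, with the second event amplifying the ee and diverting errors into a separable diastereomer), the aldolate closes on the acyl isothiouronium carbon and releases the catalyst as cis-β-lactone 10, and because the C7–O bond of a 4-(4-alkoxyaryl)oxetan-2-one ionises easily the pendant carboxylate recaptures the benzylic cation in a four-to-five ring expansion that gives the more stable 7,8-trans γ-lactone acid; the closest known reaction types are the Lewis-base-catalysed ammonium-enolate/ketene–aldehyde aldol-lactonisation, the racemic ZnCl2/Et3N (Fittig-type) paraconic acid synthesis and the ionic β-lactone to γ-lactone ring expansion, which have not been combined as one enantioselective cascade from plain succinic anhydride.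

**Step 6**
Reactants: 11 trans bis(paraconic acid)
Product: 12 bis(hydroxymethyl) bis-lactone
Conditions: BH3·SMe2 (5 equiv), THF, 0 °C → rt; H2O
Reagents that add atoms: none
Why: Chemoselective borane reduction of the carboxylic acids through acyloxyboranes is much faster than lactone reduction and touches no stereocentre.

**Step 7**
Reactants: 12 bis(hydroxymethyl) bis-lactone
Product: 13 bis-TBS bis-lactone
Conditions: TBSCl, imidazole, CH2Cl2, 0 °C → rt
Reagents that add atoms: tert-butyldimethylsilyl chloride CC(C)(C)[Si](C)(C)Cl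
Why: Silylation of the primary alcohols blocks translactonisation and alkoxide chemistry in the enolate step and adds bulk at C9 for the later facial control.

**Step 8**
Reactants: 2 guaiacol
Product: 14 2-methoxyphenyl tosylate
Conditions: TsCl, Et3N, CH2Cl2, 0 °C → rt
Reagents that add atoms: 4-toluenesulfonyl chloride Cc1ccc(cc1)S(=O)(=O)Cl
Why: O-sulfonylation makes this oxygen a weak donor, so OMe directs the next substitution and ring A is later switched off as a Friedel–Crafts nucleophile.

**Step 9**
Reactants: 14 2-methoxyphenyl tosylate, 15 dichloromethyl methyl ether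
Product: 17 isovanillin tosylate, via alpha-chloro ether 16 (not isolated)
Conditions: TiCl4 (2 equiv), CH2Cl2, 0 °C; then ice/H2O
Reagents that add atoms: water O
Why: Rieche formylation occurs para to the only strong donor (OMe), and aqueous work-up hydrolyses the α-chloro ether to the aldehyde.

**Step 10**
Reactants: 6 vanillin
Product: 18 vanillin MOM ether
Conditions: MOMCl, iPr2NEt, CH2Cl2, 0 °C → rt
Reagents that add atoms: chloromethyl methyl ether COCCl
Why: MOM protection (O-alkylation) removes the acidic phenol so that the aldehyde accepts a lithium enolate.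

**Step 11**
Reactants: 13 bis-TBS bis-lactone, 17 isovanillin tosylate, 18 vanillin MOM ether
Product: 20 unsymmetrical bis(benzylidene lactone), via bis-mesylate 19 (not isolated)
Conditions: LiN(SiMe3)2 (2.3 equiv), THF, −78 °C; 17 + 18 (1.1 equiv each, premixed); MsCl (3 equiv); DBU (5 equiv), −78 → 0 °C
Reagents that add atoms: none
Why: Lithium-enolate aldol addition followed by mesylation and E1cB elimination (aldol condensation) at both lactone α-CH2 groups creates no lasting stereocentre; the mixed product is capped at half of the material by statistics and is separated by chromatography from the two symmetric bis-adducts, which differ in their Ts and MOM content.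

**Step 12**
Reactants: 20 unsymmetrical bis(benzylidene lactone)
Product: 22 bis(α-hydroxy-α-benzyl lactone), via bis-hydroperoxide 21 (not isolated)
Conditions: Mn(dpm)3 (20 mol %), PhSiH3 (5 equiv), O2 (1 atm), iPrOH/CH2Cl2, 0 °C → rt; then P(OEt)3
Reagents that add atoms: dioxygen O=O
Why: In this Mukaiyama-type reductive α-hydroxylation (metal-hydride hydrogen-atom transfer) the manganese hydride delivers H to the benzylidene CH in the conjugate sense, the tertiary lactone α-radical at C8' is trapped by O2 on the face opposite the neighbouring C8 CH2OTBS group so that OH ends trans and the new benzyl group cis to C9 (8'S in both halves), and P(OEt)3 reduces the hydroperoxides.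

**Step 13**
Reactants: 22 bis(α-hydroxy-α-benzyl lactone)
Product: 23 hexaol
Conditions: LiBH4 (4 equiv), THF/MeOH (20:1), 0 °C → rt; aq NH4Cl
Reagents that add atoms: none
Why: Borohydride reduces the activated α-hydroxy lactones to 1,4-diols and leaves the aryl sulfonate, MOM and silyl ethers and all stereocentres untouched.

**Step 14**
Reactants: 23 hexaol
Product: 25 ring A tosylate of the target, via bis-oxolane 24 (not isolated)
Conditions: HCl (1.25 M in MeOH), 0.005 M, 45 °C
Reagents that add atoms: none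
Why: The acid strips MOM and TBS and ionises both benzylic C7–OH groups to quinone-methide-type cations that the C9' hydroxyls capture (bis-oxolane 24, aryl trans to C9, 7S), and because C7–O ionisation stays reversible the oxolane whose ring D has OMe para to its free C6 is drained irreversibly by intramolecular Friedel–Crafts attack (oxolane-to-tetralin ring expansion of the olivil-to-cycloolivil type, with ring D adding anti to the C8 CH2OH so that C1 becomes the 1,2-trans S centre), whereas the open ortho positions of ring A are meta to OMe and activated only by the sulfonate oxygen, so its oxolane survives.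

**Step 15**
Reactants: 25 ring A tosylate of the target
Product: 26 target CNP0252244.1
Conditions: KOH (10 equiv), MeOH/H2O (4:1), degassed, Ar, 60 °C; then 1 M HCl to pH 5
Reagents that add atoms: none
Why: Alkaline hydrolysis of the aryl sulfonate proceeds by attack at sulfur (S–O cleavage) and frees the last phenol, while the oxolane, the tetralin and the alcohols are inert to base at this temperature.

**Compound list**
1 | catechol | Oc1ccccc1O | starting material
2 | guaiacol | COc1ccccc1O | intermediate
3 | glyoxylic acid | O=CC(=O)O | starting material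
4 | 2-hydroxy-2-(4-hydroxy-3-methoxyphenyl)acetic acid (racemic, not isolated) | COc1cc(C(O)C(=O)O)ccc1O | intermediate
5 | 2-(4-hydroxy-3-methoxyphenyl)-2-oxoacetic acid (not isolated) | COc1cc(C(=O)C(=O)O)ccc1O | intermediate
6 | vanillin | COc1cc(C=O)ccc1O | intermediate
7 | dehydrodivanillin, 6,6'-dihydroxy-5,5'-dimethoxybiphenyl-3,3'-dicarbaldehyde | COc1cc(C=O)cc(-c2cc(C=O)cc(OC)c2O)c1O | intermediate
8 | 5,5'-dimethoxy-6,6'-bis(methoxymethoxy)biphenyl-3,3'-dicarbaldehyde | COCOc1c(OC)cc(C=O)cc1-c1cc(C=O)cc(OC)c1OCOC | intermediate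
9 | succinic anhydride | O=C1CCC(=O)O1 | starting material
10 | biaryl bearing two cis (2S,3S)-3-(carboxymethyl)-4-oxooxetan-2-yl groups (not isolated) | COCOc1c(OC)cc([C@H]2OC(=O)[C@H]2CC(=O)O)cc1-c1cc([C@H]2OC(=O)[C@H]2CC(=O)O)cc(OC)c1OCOC | intermediate
11 | (2S,3S,2'S,3'S)-2,2'-[5,5'-dimethoxy-6,6'-bis(methoxymethoxy)biphenyl-3,3'-diyl]bis(5-oxooxolane-3-carboxylic acid), 2,3-trans | COCOc1c(OC)cc([C@H]2OC(=O)C[C@@H]2C(=O)O)cc1-c1cc([C@H]2OC(=O)C[C@@H]2C(=O)O)cc(OC)c1OCOC | intermediate
12 | (4R,5S,4'R,5'S)-5,5'-(biaryl-3,3'-diyl)bis[4-(hydroxymethyl)oxolan-2-one] | COCOc1c(OC)cc([C@H]2OC(=O)C[C@@H]2CO)cc1-c1cc([C@H]2OC(=O)C[C@@H]2CO)cc(OC)c1OCOC | intermediate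
13 | bis-TBS ether of 12 | COCOc1c(OC)cc([C@H]2OC(=O)C[C@@H]2CO[Si](C)(C)C(C)(C)C)cc1-c1cc([C@H]2OC(=O)C[C@@H]2CO[Si](C)(C)C(C)(C)C)cc(OC)c1OCOC | intermediate
14 | 2-methoxyphenyl 4-methylbenzenesulfonate | COc1ccccc1OS(=O)(=O)c1ccc(C)cc1 | intermediate
15 | dichloromethyl methyl ether | COC(Cl)Cl | starting material
16 | 5-[chloro(methoxy)methyl]-2-methoxyphenyl 4-methylbenzenesulfonate (not isolated) | COc1ccc(C(Cl)OC)cc1OS(=O)(=O)c1ccc(C)cc1 | intermediate
17 | 5-formyl-2-methoxyphenyl 4-methylbenzenesulfonate (isovanillin tosylate) | COc1ccc(C=O)cc1OS(=O)(=O)c1ccc(C)cc1 | intermediate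
18 | 3-methoxy-4-(methoxymethoxy)benzaldehyde | COCOc1ccc(C=O)cc1OC | intermediate
19 | bis(β-mesyloxy) aldol adduct of 13 with 17 (ring B lactone) and 18 (ring C lactone), epimers at C7' and C8' (not isolated) | COc1ccc(C(OS(C)(=O)=O)C2C(=O)O[C@H](c3cc(OC)c(OCOC)c(-c4cc([C@H]5OC(=O)C(C(OS(C)(=O)=O)c6ccc(OCOC)c(OC)c6)[C@@H]5CO[Si](C)(C)C(C)(C)C)cc(OC)c4OCOC)c3)[C@H]2CO[Si](C)(C)C(C)(C)C)cc1OS(=O)(=O)c1ccc(C)cc1 | intermediate
20 | bis[(E)-3-benzylidene-(4R,5S)-lactone]: ring B lactone with 4-methoxy-3-(tosyloxy)benzylidene, ring C lactone with 3-methoxy-4-(methoxymethoxy)benzylidene | COc1ccc(/C=C2/C(=O)O[C@H](c3cc(OC)c(OCOC)c(-c4cc([C@H]5OC(=O)/C(=C/c6ccc(OCOC)c(OC)c6)[C@@H]5CO[Si](C)(C)C(C)(C)C)cc(OC)c4OCOC)c3)[C@H]2CO[Si](C)(C)C(C)(C)C)cc1OS(=O)(=O)c1ccc(C)cc1 | intermediate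
21 | bis(3-hydroperoxy-3-benzyl) lactone, (3S,4R,5S) in both rings (not isolated) | COc1ccc(C[C@@]2(OO)C(=O)O[C@H](c3cc(OC)c(OCOC)c(-c4cc([C@H]5OC(=O)[C@](OO)(Cc6ccc(OCOC)c(OC)c6)[C@@H]5CO[Si](C)(C)C(C)(C)C)cc(OC)c4OCOC)c3)[C@H]2CO[Si](C)(C)C(C)(C)C)cc1OS(=O)(=O)c1ccc(C)cc1 | intermediate
22 | bis(3-hydroxy-3-benzyl) lactone, (3S,4R,5S) in both rings | COc1ccc(C[C@@]2(O)C(=O)O[C@H](c3cc(OC)c(OCOC)c(-c4cc([C@H]5OC(=O)[C@](O)(Cc6ccc(OCOC)c(OC)c6)[C@@H]5CO[Si](C)(C)C(C)(C)C)cc(OC)c4OCOC)c3)[C@H]2CO[Si](C)(C)C(C)(C)C)cc1OS(=O)(=O)c1ccc(C)cc1 | intermediate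
23 | open-chain hexaol, (7S,8R,8'S) in both halves, C9 as OTBS, free OH at C7, C8' and C9' | COc1ccc(C[C@@]([C@H](CO[Si](C)(C)C(C)(C)C)[C@H](O)c2cc(OC)c(OCOC)c(-c3cc([C@@H](O)[C@@H](CO[Si](C)(C)C(C)(C)C)[C@](O)(CO)Cc4ccc(OCOC)c(OC)c4)cc(OC)c3OCOC)c2)(O)CO)cc1OS(=O)(=O)c1ccc(C)cc1 | intermediate
24 | bis-oxolane, (2S,3R,4S) in both rings, free phenols on rings B, C and D, OTs on ring A (not isolated) | COc1ccc(C[C@@]2(O)CO[C@H](c3cc(OC)c(O)c(-c4cc([C@H]5OC[C@](O)(Cc6ccc(O)c(OC)c6)[C@@H]5CO)cc(OC)c4O)c3)[C@H]2CO)cc1OS(=O)(=O)c1ccc(C)cc1 | intermediate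
25 | target with the ring A phenol as tosylate: (2S,3R,4S)-oxolane and (1S,2S,3S)-tetralin | COc1ccc(C[C@@]2(O)CO[C@H](c3cc(OC)c(O)c(-c4cc([C@H]5c6cc(O)c(OC)cc6C[C@@](O)(CO)[C@@H]5CO)cc(OC)c4O)c3)[C@H]2CO)cc1OS(=O)(=O)c1ccc(C)cc1 | intermediate
26 | CNP0252244.1 | COc1ccc(C[C@@]2(O)CO[C@H](c3cc(OC)c(O)c(-c4cc([C@H]5c6cc(O)c(OC)cc6C[C@@](O)(CO)[C@@H]5CO)cc(OC)c4O)c3)[C@H]2CO)cc1O | target

**Step count**
- Total steps: 15.
- Longest linear sequence: 12 (steps 1–7 and 11–15).

**Three steps most likely to fail**

Step 5 (proposed new cascade). The acyl isothiouronium may not enolise. Intermediate 10 may lose CO2 to a styrene instead of expanding. The ee may be low. The fallback uses known auxiliary chemistry; it sets out from 9 and 8 and comes back at 11. The lithium salt of (S)-4-benzyl-1,3-oxazolidin-2-one opens 9 to the imide acid F1. MeI/K2CO3 then gives the methyl ester imide F2. A Bu2BOTf/iPr2NEt Evans syn aldol of F2 (2.4 equiv) with 8 gives the (7S,8S) bis-aldol F3. Catalytic pyridinium tosylate closes each C7–OH onto its methyl ester to give the trans bis(lactone imide) F4. LiOH/H2O2, then Na2SO3 and acidification, removes the auxiliary and gives 11.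

Step 11 (mixed double condensation). The yield is capped at one half by statistics. DBU could also epimerise C8 or open the lactone by vinylogous elimination. The fallback makes the biaryl bond last; it sets out from 6 and comes back at 20.
- Br2 in AcOH gives 5-bromovanillin F5, and MOMCl/iPr2NEt gives its MOM ether F6.
- The chemistry of step 5 on the single aldehyde gives, through the β-lactone acid F7, the trans lactone acid F8.
- BH3·SMe2 gives the alcohol F9, and TBSCl gives the silyl ether F10.
- F10 is condensed separately, as in step 11, with 17 (through mesylate F11 to bromide F12) and with 18 (through mesylate F13 to bromide F14).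
- Miyaura borylation of F14 (B2pin2, Pd(dppf)Cl2, KOAc, dioxane, 80 °C) gives the boronate F15.
- Suzuki–Miyaura coupling of F12 with F15 (Pd(dppf)Cl2, K3PO4, dioxane/H2O, 80 °C; the aryl tosylate is inert to this catalyst) gives 20 as the only biaryl.

Step 12 (reductive hydroxylation). Hydrogen-atom transfer may go to C8' and give benzylic oxidation at C7', or the facial ratio may be modest.

**Further compounds**
F1 | step 5 | 4-[(4S)-4-benzyl-2-oxo-1,3-oxazolidin-3-yl]-4-oxobutanoic acid | O=C(O)CCC(=O)N1[C@@H](Cc2ccccc2)COC1=O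
F2 | step 5 | methyl 4-[(4S)-4-benzyl-2-oxo-1,3-oxazolidin-3-yl]-4-oxobutanoate | COC(=O)CCC(=O)N1[C@@H](Cc2ccccc2)COC1=O
F3 | step 5 | (7S,8S) bis syn-aldol of 8 with F2 | COCOc1c(OC)cc([C@@H](O)[C@H](CC(=O)OC)C(=O)N2[C@@H](Cc3ccccc3)COC2=O)cc1-c1cc([C@@H](O)[C@H](CC(=O)OC)C(=O)N2[C@@H](Cc3ccccc3)COC2=O)cc(OC)c1OCOC
F4 | step 5 | trans bis(lactone imide) | COCOc1c(OC)cc([C@H]2OC(=O)C[C@@H]2C(=O)N3[C@@H](Cc4ccccc4)COC3=O)cc1-c1cc([C@H]2OC(=O)C[C@@H]2C(=O)N3[C@@H](Cc4ccccc4)COC3=O)cc(OC)c1OCOC
F5 | step 11 | 5-bromovanillin | COc1cc(C=O)cc(Br)c1O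
F6 | step 11 | 3-bromo-5-methoxy-4-(methoxymethoxy)benzaldehyde | COCOc1c(Br)cc(C=O)cc1OC
F7 | step 11 | cis (2S,3S)-β-lactone acid of F6 (not isolated) | COCOc1c(Br)cc([C@H]2OC(=O)[C@H]2CC(=O)O)cc1OC
F8 | step 11 | (2S,3S)-2-aryl-5-oxooxolane-3-carboxylic acid of F6 | COCOc1c(Br)cc([C@H]2OC(=O)C[C@@H]2C(=O)O)cc1OC
F9 | step 11 | (4R,5S)-5-aryl-4-(hydroxymethyl)oxolan-2-one | COCOc1c(Br)cc([C@H]2OC(=O)C[C@@H]2CO)cc1OC
F10 | step 11 | TBS ether of F9 | COCOc1c(Br)cc([C@H]2OC(=O)C[C@@H]2CO[Si](C)(C)C(C)(C)C)cc1OC
F11 | step 11 | β-mesyloxy aldol adduct of F10 with 17 (not isolated) | COc1ccc(C(OS(C)(=O)=O)C2C(=O)O[C@H](c3cc(OC)c(OCOC)c(Br)c3)[C@H]2CO[Si](C)(C)C(C)(C)C)cc1OS(=O)(=O)c1ccc(C)cc1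
F12 | step 11 | ring A/ring B (E)-benzylidene lactone bromide | COc1ccc(/C=C2/C(=O)O[C@H](c3cc(OC)c(OCOC)c(Br)c3)[C@H]2CO[Si](C)(C)C(C)(C)C)cc1OS(=O)(=O)c1ccc(C)cc1
F13 | step 11 | β-mesyloxy aldol adduct of F10 with 18 (not isolated) | COCOc1ccc(C(OS(C)(=O)=O)C2C(=O)O[C@H](c3cc(OC)c(OCOC)c(Br)c3)[C@H]2CO[Si](C)(C)C(C)(C)C)cc1OC
F14 | step 11 | ring D/ring C (E)-benzylidene lactone bromide | COCOc1ccc(/C=C2/C(=O)O[C@H](c3cc(OC)c(OCOC)c(Br)c3)[C@H]2CO[Si](C)(C)C(C)(C)C)cc1OC
F15 | step 11 | pinacol boronate of F14 | COCOc1ccc(/C=C2/C(=O)O[C@H](c3cc(OC)c(OCOC)c(B4OC(C)(C)C(C)(C)O4)c3)[C@H]2CO[Si](C)(C)C(C)(C)C)cc1OC
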